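The ratio 2[left-handed substrate]/([left-handed substrate]+[right-handed substrate]) is exactly what the excess of right-handed substrate falls short of purity, so in this kinetic resolution we need not reckon the large number, only this small correction, the shortfall.

| flask | left-handed substrate | right-handed substrate | reagent | free catalyst | remark | time |
|---|---|---|---|---|---|---|
| amber | 0.10 M | 0.10 M | 0.20 M | 0.18 mM | the very flask that is asked about, followed so far |  |
| flask | 0.10 M | 0.10 M | 0.200 M | 0.18 mM |  | 25 min |

amber run (percent of the left-handed substrate and right-handed substrate together charged)

| time / min | right-handed substrate / % | left-handed substrate / % | left-handed product / % |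
|---|---|---|---|
| 0.833 | 49.5 | 29.2 | 15.0 |
| 2.00 | 48.5 | 15.2 | 21.5 |
| 4.00 | 47.9 | 5.5 | 24.5 |
| 10.0 | 44.6 | 0.6 | 27.3 |

(readings scatter by 0.3 percentage points)

- free catalyst is single-handed; left-handed substrate and right-handed substrate are mirror images of each other, charged as a racemate, each of them at the stated concentration

1. whether the excess of right-handed substrate over left-handed substrate among what is left of the two reaches 80% by 25 min (yes / no)
2. the highest excess of right-handed substrate over left-handed substrate among what is left of the two up to 25 min

The amber run, which is this very flask followed so far, gives a shortfall of 20.6% at 4.00 min and 2.65% at 10.0 min, the second resting on a reading uncertain by half. The level asked for means a shortfall of 20.0%, and the later amber value already lies below it, so the dispute over this flask concerns the highest excess.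

The first chemist takes the fall as steady and defines the fall constant of the shortfall, the logarithm of the ratio of two shortfalls divided by the time between them, here 0.341 min⁻¹, a halving every 2.03 min. Carried to 25 min, it leaves 0.0158%, an excess of >99.9%. The second chemist expects the tail to stop, so that the shortfall stays near its last value and the excess near 97.3%.

The forecast sides with the first on the direction of the tail, gives yes and, as a figure of its own, 99.7%, and names as a doubt “a possible floor in the left-handed substrate”.

This flask gives yes and >99.9%, passing 80% at 4.15 min with 47.6% of right-handed substrate left, so the floor view is left the stretch up to 10.0 min, where the reading stood 2.00 standard deviations above nothing.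

    free catalyst + left-handed substrate ⇌ catalyst intermediate A (K = 15.0 M⁻¹, k = 46000 M⁻¹ s⁻¹)
    free catalyst + right-handed substrate ⇌ catalyst intermediate B (K = 10.0 M⁻¹, k = 4500 M⁻¹ s⁻¹)
    reagent + catalyst intermediate A → free catalyst + left-handed product (k = 100 M⁻¹ s⁻¹)
    reagent + catalyst intermediate B → free catalyst + right-handed product (k = 3.30 M⁻¹ s⁻¹)
    left-handed product ⇌ right-handed product (k = 0.0150 s⁻¹)
    2 free catalyst ⇌ resting dimer, settled at all times (K = 5800 M⁻¹)
    reagent ⇌ dormant form (K = 0.250, k = 0.0680 s⁻¹)

At 12.5 min the shortfall in this flask is 0.580%, against 1.13% from the fall constant. At 1.14 min in this flask, left-handed substrate took up free catalyst 5.2 times as fast as right-handed substrate did, each forward step alone, and its half-life by that forward step alone, 0.28 s, was short against 25 min. The backward turnover of that step stood at 99.6% of the forward one, and the half-life of reagent by the step making left-handed product grew from 2.9 min at 1.14 min to 1200 h at 25.0 min.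

The readings are simulated on assumed constants; the scatter is artificial.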